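We must read this flask at 2.0 min, and a neighbour with the same charge at 50 s, so we want a reckoning that carries from one reading to the other.

Q 30 mM; X 3.00 mM; time 2.0 min

    Q + X → Z + X + J (k1 = 2.7 L mol⁻¹ s⁻¹)
    Z → L (k2 = 0.0035 s⁻¹)
    Z ⇌ D + X, settled at all times (K3 = 1.3 × 10⁻⁹ M)
    Q → Z + J (k4 = 4.1 × 10⁻⁵ s⁻¹)
    Q ⇌ G (K5 = 0.75, k5 = 0.013 s⁻¹)

* part of the Q that has reacted at 2.0 min
* pH of the solution at 2.0 min

- X is the free proton; pH is minus the decimal logarithm of its molar concentration
- what has gone from Q into another species counts as reacted, even if it can come back
- run time (flask): 2.0 min

The route through X returns its X, and the balance with D adds X only as D forms. Even with the whole charge of Q turned into Z, D would reach 1.30 × 10⁻⁵ mM, far less than the 3.00 mM of X, so c(X) and the pH stay as charged. The routes from Q to Z then form a pseudo-first-order loss with constant 0.00814 s⁻¹, which by itself gives 62.3 % reacted.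

But Q passes into G at 0.013 s⁻¹, faster than that loss, and G returns at 0.0173 s⁻¹, so Q is refilled while G counts as reacted. The exchange relaxes with a half-life of 0.381 min, shorter than the run, so Q and G soon fall as one pool. With the balance share 57.1 % as Q, that pool drains at 0.00465 s⁻¹.

Yet the loss constant, though less than the sum of the forward and return constants, is 26.9 % of it, so once the pool falls as one, Q stands below its balance share. While the pool falls at one constant, the share as Q is the return constant minus the drain constant, divided by that difference plus the forward constant. Putting our answer back gives 0.00402 s⁻¹, and another round gives 0.00412 s⁻¹. This is the drain constant, the loss constant times the share of the falling pool that stands as Q.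

One objection remains: the flask starts with no G. That adds a term with constant 0.0344 s⁻¹, faster than the drain, and the starting slope gives the slow term a weight of 0.437. We commit to 72.4 % reacted.

The forecast gives 72.4 % and pH 2.52, and says that this much “has reacted, counting Q held as G”. It solves the same two-rate system, so this match checks nothing.

The simulated flask gives 72.4 % and pH 2.52, with X at 100 % of its charge. Its pool of Q and G falls from 69.4 % at 1.00 min to 53.2 % at 2.00 min, a reading of 0.00445 s⁻¹ against our drain constant of 0.00412 s⁻¹. For the neighbour flask read at 50 s, the same constants and weight give 54.3 % reacted, and the simulation of that flask gives 54.3 %, with Q at 45.7 % and J at 27.0 %.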